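**Strategy**

Ring C is disconnected at O1–C2 and C3–C4. This exposes the ortho relationship of the phenolic O1 and the carbonyl carbon C4 on ring A, i.e. a salicylaldehyde, and leaves C2–C3 as the β- and α-carbons of a cinnamaldehyde. An amine-catalysed domino oxa-Michael/aldol condensation joins both in one operation and sets C2 (R) under catalyst control. Its product, a 2-aryl-2H-chromene-3-carbaldehyde, carries C4 as an alkene CH and a formyl group on C3 that the target lacks; dihydroxylation, oxidation at C4 with retro-Claisen loss of the formyl group and O-methylation then give the 3-methoxy-4-ketone, whose trans C3 centre forms under thermodynamic control.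

Key step: step 6

Remark: 3-hydroxy-4,5-dimethoxybenzaldehyde is taken as a purchasable building block; the sense of induction in step 6 is derived from the usual face-shielding model of diarylprolinol silyl ethers, and the enantiomeric catalyst is equally available.

**Route**

Step 1
Reactants: 1 3,4,5-trimethoxyphenol
Product: 2 6-hydroxy-2,3,4-trimethoxybenzaldehyde
Conditions: MgCl2 (1.5 equiv), Et3N (3.75 equiv), (CH2O)n (6 equiv), MeCN, reflux
Reagents that add atoms: paraformaldehyde (as formaldehyde), C=O
Why: Magnesium phenoxide-directed ortho-formylation; the para position is blocked and the two ortho positions are equivalent, so a single aldehyde should form.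

Step 2
Reactants: 2 6-hydroxy-2,3,4-trimethoxybenzaldehyde
Product: 3 2,3,6-trihydroxy-4-methoxybenzaldehyde
Conditions: BCl3 (3.5 equiv), CH2Cl2, −78 °C to rt, argon; then H2O
Reagents that add atoms: none
Why: Chelation-controlled Lewis acid ether cleavage: boron held between the formyl oxygen and the ortho methoxy group cleaves the C2 ether, the aryloxyborane so formed directs cleavage of the neighbouring C3 ether, and the C4 methoxy group, para to the formyl group and outside any chelate, should survive.

Step 3
Reactants: 3 2,3,6-trihydroxy-4-methoxybenzaldehyde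
Product: 4 5-hydroxy-7-methoxy-2,2-diphenyl-1,3-benzodioxole-4-carbaldehyde
Conditions: Ph2CCl2 (1.2 equiv), Ph2O, 175 °C, argon
Reagents that add atoms: dichlorodiphenylmethane, ClC(Cl)(c1ccccc1)c1ccccc1
Why: Ketal formation with a gem-dichloride: only the vicinal 2,3-dihydroxy pair can close the five-membered dioxole, so the chelated 6-OH, the future O1, stays as the only free phenol.

Step 4
Reactants: 5 3-hydroxy-4,5-dimethoxybenzaldehyde
Product: 6 3-(benzyloxy)-4,5-dimethoxybenzaldehyde
Conditions: BnBr, K2CO3, DMF, rt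
Reagents that add atoms: benzyl bromide, BrCc1ccccc1
Why: Williamson ether synthesis on the only phenol; the benzyl group masks the future 3'-OH until the last step.

Step 5
Reactants: 6 3-(benzyloxy)-4,5-dimethoxybenzaldehyde
Product: 7 (E)-3-[3-(benzyloxy)-4,5-dimethoxyphenyl]prop-2-enal
Conditions: Ph3P=CHCHO (1.1 equiv), toluene, 80 °C
Reagents that add atoms: (triphenylphosphoranylidene)acetaldehyde, O=CC=P(c1ccccc1)(c1ccccc1)c1ccccc1
Why: Wittig olefination with a stabilised ylide, which should give the (E)-enal; keeping the ylide near one equivalent limits a second homologation.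

Step 6
Reactants: 4 5-hydroxy-7-methoxy-2,2-diphenyl-1,3-benzodioxole-4-carbaldehyde; 7 (E)-3-[3-(benzyloxy)-4,5-dimethoxyphenyl]prop-2-enal
Product: 8 (2R)-2-[3-(benzyloxy)-4,5-dimethoxyphenyl]-7-methoxy-5,6-[(diphenylmethylene)dioxy]-2H-chromene-3-carbaldehyde
Conditions: (S)-α,α-diphenylprolinol trimethylsilyl ether (20 mol %), 2-nitrobenzoic acid (20 mol %), toluene, rt to 40 °C
Reagents that add atoms: none
Why: The secondary amine condenses with enal 7 to an (E)-iminium ion; the phenolic O1–H of 4 adds to Cβ (the future C2), the enamine so formed attacks the neighbouring formyl carbon (the future C4) through its α-carbon (the future C3), and loss of water followed by hydrolysis releases the catalyst. The closest known reaction type is exactly this amine-catalysed domino oxa-Michael/aldol condensation of salicylaldehydes with β-aryl enals. Ring C is closed by the aldol step in a 6-(enolexo)-exo-trig mode, the oxa-Michael step being intermolecular. C2 is the only stereocentre formed and is controlled by the catalyst: the diphenyl(silyloxy)methyl group of the (S)-amine shields one face of the iminium ion, so that O1 should add to the Si face of Cβ, which corresponds to 2R. The step needs site selectivity among the ring-A oxygens and chemoselectivity between two aldehydes; the ketal leaves O1 as the only free phenol, aldehyde 4 has no α-hydrogen and enal 7 no γ-hydrogen, so only the crossed sequence is open, and the irreversible dehydration pulls the reversible oxa-Michael addition forward.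

Step 7
Reactants: 8 (2R)-2-[3-(benzyloxy)-4,5-dimethoxyphenyl]-7-methoxy-5,6-[(diphenylmethylene)dioxy]-2H-chromene-3-carbaldehyde
Product: 9 (2R,3S,4S)-2-[3-(benzyloxy)-4,5-dimethoxyphenyl]-3,4-dihydroxy-7-methoxy-5,6-[(diphenylmethylene)dioxy]chromane-3-carbaldehyde
Conditions: OsO4 (5 mol %), NMO (1.5 equiv), acetone/H2O 4:1, rt
Reagents that add atoms: N-methylmorpholine N-oxide, C[N+]1([O-])CCOCC1; water, O
Why: Catalytic osmylation with amine N-oxide reoxidation (syn-dihydroxylation) of the C3=C4 bond, expected anti to the 2-aryl group; the new C3 and C4 centres are transient, since C4 is oxidised and C3 is reset in step 8, so both diastereomers would converge.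

Step 8
Reactants: 9 (2R,3S,4S)-2-[3-(benzyloxy)-4,5-dimethoxyphenyl]-3,4-dihydroxy-7-methoxy-5,6-[(diphenylmethylene)dioxy]chromane-3-carbaldehyde
Product: 11 (2R,3R)-2-[3-(benzyloxy)-4,5-dimethoxyphenyl]-3-hydroxy-7-methoxy-5,6-[(diphenylmethylene)dioxy]chroman-4-one, via keto aldehyde 10 (not isolated)
Conditions: IBX (1.5 equiv), DMSO, rt; then K2CO3 (0.2 equiv), MeOH, 0 °C, short contact, AcOH quench
Reagents that add atoms: none
Why: IBX oxidises the secondary benzylic C4–OH of the 1,2-diol to the ketone without C–C cleavage; methoxide then attacks the non-enolisable formyl group (retro-Claisen deformylation), and C-protonation of the enediolate sets C3 under thermodynamic control as the 2,3-trans (diequatorial, 3R) ketol.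

Step 9
Reactants: 11 (2R,3R)-2-[3-(benzyloxy)-4,5-dimethoxyphenyl]-3-hydroxy-7-methoxy-5,6-[(diphenylmethylene)dioxy]chroman-4-one
Product: 12 (2R,3R)-2-[3-(benzyloxy)-4,5-dimethoxyphenyl]-3,7-dimethoxy-5,6-[(diphenylmethylene)dioxy]chroman-4-one
Conditions: Me3OBF4 (3 equiv), 1,8-bis(dimethylamino)naphthalene (3 equiv), 4 Å MS, CH2Cl2, 0 °C to rt
Reagents that add atoms: trimethyloxonium tetrafluoroborate, C[O+](C)C.F[B-](F)(F)F
Why: O-Alkylation of the C3 hydroxyl by a trialkyloxonium salt buffered by a non-nucleophilic amine; the C3–O bond is not broken, so the 3R configuration is retained.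

Step 10
Reactants: 12 (2R,3R)-2-[3-(benzyloxy)-4,5-dimethoxyphenyl]-3,7-dimethoxy-5,6-[(diphenylmethylene)dioxy]chroman-4-one
Product: 13 (2R,3R)-5,6-dihydroxy-2-(3-hydroxy-4,5-dimethoxyphenyl)-3,7-dimethoxychroman-4-one (CNP0075601.1)
Conditions: H2 (1 atm), Pd/C (10 wt %), EtOAc/MeOH, rt
Reagents that add atoms: none
Why: Hydrogenolysis over palladium cleaves the benzyl ether and both benzylic C–O bonds of the diphenylmethylene ketal in one operation, freeing the three phenols; the aryl ketone and the methyl ethers are not expected to react under these conditions.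

**Compound list**

1 | 3,4,5-trimethoxyphenol | COc1cc(O)cc(OC)c1OC | starting material
2 | 6-hydroxy-2,3,4-trimethoxybenzaldehyde | COc1cc(O)c(C=O)c(OC)c1OC | intermediate
3 | 2,3,6-trihydroxy-4-methoxybenzaldehyde | COc1cc(O)c(C=O)c(O)c1O | intermediate
4 | 5-hydroxy-7-methoxy-2,2-diphenyl-1,3-benzodioxole-4-carbaldehyde | COc1cc(O)c(C=O)c2OC(c3ccccc3)(c3ccccc3)Oc12 | intermediate
5 | 3-hydroxy-4,5-dimethoxybenzaldehyde | COc1cc(C=O)cc(O)c1OC | starting material
6 | 3-(benzyloxy)-4,5-dimethoxybenzaldehyde | COc1cc(C=O)cc(OCc2ccccc2)c1OC | intermediate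
7 | (E)-3-[3-(benzyloxy)-4,5-dimethoxyphenyl]prop-2-enal | COc1cc(/C=C/C=O)cc(OCc2ccccc2)c1OC | intermediate
8 | (2R)-2-[3-(benzyloxy)-4,5-dimethoxyphenyl]-7-methoxy-5,6-[(diphenylmethylene)dioxy]-2H-chromene-3-carbaldehyde | COc1cc2c(c3OC(c4ccccc4)(c4ccccc4)Oc31)C=C(C=O)[C@@H](c1cc(OC)c(OC)c(OCc3ccccc3)c1)O2 | intermediate
9 | (2R,3S,4S)-2-[3-(benzyloxy)-4,5-dimethoxyphenyl]-3,4-dihydroxy-7-methoxy-5,6-[(diphenylmethylene)dioxy]chromane-3-carbaldehyde (3,4-cis-diol, 3-OH trans to the 2-aryl group) | COc1cc2c(c3OC(c4ccccc4)(c4ccccc4)Oc31)[C@H](O)[C@@](O)(C=O)[C@@H](c1cc(OC)c(OC)c(OCc3ccccc3)c1)O2 | intermediate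
10 | (2R,3S)-2-[3-(benzyloxy)-4,5-dimethoxyphenyl]-3-hydroxy-7-methoxy-4-oxo-5,6-[(diphenylmethylene)dioxy]chromane-3-carbaldehyde (keto aldehyde, not isolated) | COc1cc2c(c3OC(c4ccccc4)(c4ccccc4)Oc31)C(=O)[C@@](O)(C=O)[C@@H](c1cc(OC)c(OC)c(OCc3ccccc3)c1)O2 | intermediate
11 | (2R,3R)-2-[3-(benzyloxy)-4,5-dimethoxyphenyl]-3-hydroxy-7-methoxy-5,6-[(diphenylmethylene)dioxy]chroman-4-one | COc1cc2c(c3OC(c4ccccc4)(c4ccccc4)Oc31)C(=O)[C@H](O)[C@@H](c1cc(OC)c(OC)c(OCc3ccccc3)c1)O2 | intermediate
12 | (2R,3R)-2-[3-(benzyloxy)-4,5-dimethoxyphenyl]-3,7-dimethoxy-5,6-[(diphenylmethylene)dioxy]chroman-4-one | COc1cc2c(c3OC(c4ccccc4)(c4ccccc4)Oc31)C(=O)[C@H](OC)[C@@H](c1cc(OC)c(OC)c(OCc3ccccc3)c1)O2 | intermediate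
13 | (2R,3R)-5,6-dihydroxy-2-(3-hydroxy-4,5-dimethoxyphenyl)-3,7-dimethoxychroman-4-one | COc1cc2c(c(O)c1O)C(=O)[C@H](OC)[C@@H](c1cc(O)c(OC)c(OC)c1)O2 | target

**Step count and risks**

Total step count: 10. Longest linear sequence: 8 steps (steps 1, 2, 3, 6, 7, 8, 9, 10, from 1).

Steps most likely to fail:

Step 9. The C3 hydroxyl is hydrogen-bonded to the C4 carbonyl and flanked by the 2-aryl group, so alkylation may be slow. Long exposure to the amine base could let the ketone enolise towards C3, which would erode the trans relationship, open ring C by β-elimination of O1, or lead on to the flavonol by air oxidation. Fallback: setting out from 11, the methyl group is transferred under acid instead of base. (Trimethylsilyl)diazomethane and 48 % aqueous HBF4 in CH2Cl2 at 0 °C generate a methyldiazonium ion that the hydroxyl captures, in a medium where no enolate can form. This returns to the route at 12 and passes through no new compound (F0).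

Step 8. Oxidative C–C cleavage of the vicinal diol or of the α-hydroxy aldehyde may compete with oxidation at C4. In the basic deformylation the enediolate may also expel O1 (ring opening to the chalcone), which would scramble C2. Fallback: from 9, the extra carbon is removed as CO2 under neutral conditions instead of as formate under base. NaClO2, NaH2PO4 and 2-methyl-2-butene in t-BuOH/H2O should give the α-hydroxy acid F1. IBX in DMSO then oxidises C4–OH to the β-keto acid F2, which should lose CO2 on warming to 40 °C and tautomerise to the ketol, returning to the route at 11.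

Step 6. The formyl group of 4 is flanked by two oxygen substituents and is strongly deactivated by three donor oxygens, so the aldol closure may be slow. The reversible oxa-Michael adduct would then revert, and a slower, unselective background cyclisation would lower the enantiomeric purity. Fallback: from 4 and 6, ring C is built by the chalcone epoxide route, in which C2–C3 comes from a condensation and O1–C2 from an epoxide opening.
- MOMCl and i-Pr2NEt give the MOM ether F3.
- MeMgBr in THF gives the carbinol F4.
- MnO2 gives the methyl ketone F5.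
- Claisen–Schmidt condensation with 6 (KOH, EtOH) gives the chalcone F6.
- Juliá–Colonna epoxidation (poly-L-leucine, urea–H2O2, DBU, THF) should give the (2R,3S)-epoxy ketone F7.
- HCl in MeOH removes the MOM group, and the freed phenol opens the epoxide at the benzylic carbon with inversion (6-endo), returning to the route at 11.

**Further compounds**

F0 | step 9 | none | none
F1 | step 8 | (2R,3S,4S)-2-[3-(benzyloxy)-4,5-dimethoxyphenyl]-3,4-dihydroxy-7-methoxy-5,6-[(diphenylmethylene)dioxy]chromane-3-carboxylic acid | COc1cc2c(c3OC(c4ccccc4)(c4ccccc4)Oc31)[C@H](O)[C@@](O)(C(=O)O)[C@@H](c1cc(OC)c(OC)c(OCc3ccccc3)c1)O2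
F2 | step 8 | (2R,3R)-2-[3-(benzyloxy)-4,5-dimethoxyphenyl]-3-hydroxy-7-methoxy-4-oxo-5,6-[(diphenylmethylene)dioxy]chromane-3-carboxylic acid | COc1cc2c(c3OC(c4ccccc4)(c4ccccc4)Oc31)C(=O)[C@@](O)(C(=O)O)[C@@H](c1cc(OC)c(OC)c(OCc3ccccc3)c1)O2
F3 | step 6 | 7-methoxy-5-(methoxymethoxy)-2,2-diphenyl-1,3-benzodioxole-4-carbaldehyde | COCOc1cc(OC)c2OC(c3ccccc3)(c3ccccc3)Oc2c1C=O
F4 | step 6 | 1-[7-methoxy-5-(methoxymethoxy)-2,2-diphenyl-1,3-benzodioxol-4-yl]ethan-1-ol (racemic) | COCOc1cc(OC)c2OC(c3ccccc3)(c3ccccc3)Oc2c1C(C)O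
F5 | step 6 | 1-[7-methoxy-5-(methoxymethoxy)-2,2-diphenyl-1,3-benzodioxol-4-yl]ethan-1-one | COCOc1cc(OC)c2OC(c3ccccc3)(c3ccccc3)Oc2c1C(C)=O
F6 | step 6 | (E)-3-[3-(benzyloxy)-4,5-dimethoxyphenyl]-1-[7-methoxy-5-(methoxymethoxy)-2,2-diphenyl-1,3-benzodioxol-4-yl]prop-2-en-1-one | COCOc1cc(OC)c2OC(c3ccccc3)(c3ccccc3)Oc2c1C(=O)/C=C/c1cc(OC)c(OC)c(OCc2ccccc2)c1
F7 | step 6 | [(2R,3S)-3-[3-(benzyloxy)-4,5-dimethoxyphenyl]oxiran-2-yl][7-methoxy-5-(methoxymethoxy)-2,2-diphenyl-1,3-benzodioxol-4-yl]methanone | COCOc1cc(OC)c2OC(c3ccccc3)(c3ccccc3)Oc2c1C(=O)[C@H](O1)[C@@H]1c1cc(OC)c(OC)c(OCc2ccccc2)c1
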